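The target is viewed with germacrane numbering. It is a ten-membered carbocycle (C1–C10) whose C3 and C10 are bridged by the oxygen of a 3(2H)-furanone ring (O–C3=C2–C1(=O)–C10). The route rests on cutting C1–C2, a bond common to carbocycle and furanone, together with the O–C10 bridge bond, which opens both rings at once. The precursor is a trans-α-methylene-γ-butyrolactone with a (Z)-methyl enone on C6 and an α-mesyloxy acid chain on C7. In one operation the methyl ketone (C,O-bis-nucleophile) and the α-mesyloxyacyl chloride (1,2-bis-electrophile) combine. Macrocyclising C-acylation, then invertive O-alkylation, gives the oxa-bridged bicycle and the C10 stereocentre.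

Key step: step 15

Assumption: tert-butyl pyruvate (12) and (R)-2-methylbutanoic acid (17) are taken as purchasable. Locants: C1 furanone C=O, C2 furanone CH, C3 furanone O–C=, C4=C5 ring alkene, C6 lactone O–CH, C7, C8 ester carbinol, C9 CH2, C10 quaternary C, C11–C13 methylene lactone, C14 CH3, C15 CH2O.

Step 1
Reactants: 1 but-2-yne-1,4-diol
Product: 2 4-[(tert-butyldiphenylsilyl)oxy]but-2-yn-1-ol
Conditions: TBDPSCl (diol in excess), imidazole, DMF, 0 °C to rt
Reagents that add atoms: tert-butyldiphenylsilyl chloride, CC(C)(C)[Si](Cl)(c1ccccc1)c1ccccc1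
Why: Silyl ether formation on a symmetric diol used in excess should stop at the mono-ether, leaving one propargylic OH to direct step 2.

Step 2
Reactants: 2 4-[(tert-butyldiphenylsilyl)oxy]but-2-yn-1-ol
Product: 4 (Z)-4-[(tert-butyldiphenylsilyl)oxy]-3-iodobut-2-en-1-ol, via cyclic sodium vinylalanate 3 (not isolated)
Conditions: Red-Al, THF, 0 °C; then I2, THF, −78 °C to 0 °C
Reagents that add atoms: iodine, II
Why: Hydroxyl-directed trans-hydroalumination of the propargylic alcohol puts aluminium on the distal alkyne carbon (C4) in a five-membered alanate, and iodinolysis with retention should give only the Z-iodide, which fixes the C4=C5 geometry of the target.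

Step 3
Reactants: 4 (Z)-4-[(tert-butyldiphenylsilyl)oxy]-3-iodobut-2-en-1-ol
Product: 5 (Z)-4-[(tert-butyldiphenylsilyl)oxy]-3-iodobut-2-enal
Conditions: MnO2, CH2Cl2, rt
Reagents that add atoms: none
Why: Allylic alcohol oxidation with MnO2 is neutral and should keep both the Z geometry and the C–I bond.

Step 4
Reactants: 5 (Z)-4-[(tert-butyldiphenylsilyl)oxy]-3-iodobut-2-enal
Product: 6 (3S,4Z)-6-[(tert-butyldiphenylsilyl)oxy]-5-iodohexa-1,4-dien-3-ol
Conditions: CH2=CHMgBr, ZnCl2, Et2O, then 1,4-dioxane (Mg salts precipitated); (−)-MIB (5 mol %), toluene, −20 to 0 °C; dilute HCl quench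
Reagents that add atoms: vinylmagnesium bromide, C=C[Mg]Br (delivers the vinyl group via divinylzinc, C=C[Zn]C=C)
Why: In this amino-alcohol-catalysed enantioselective alkenylzinc 1,2-addition, (−)-MIB directs Si-face attack as in its other organozinc additions, which should set C6 as (S) while iodine is present.

Step 5
Reactants: 6 (3S,4Z)-6-[(tert-butyldiphenylsilyl)oxy]-5-iodohexa-1,4-dien-3-ol; 7 2-(bromomethyl)acrylic acid
Product: 8 (3S,4Z)-6-[(tert-butyldiphenylsilyl)oxy]-5-iodohexa-1,4-dien-3-yl 2-(bromomethyl)acrylate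
Conditions: DCC, DMAP (cat.), CH2Cl2, −10 to 0 °C
Reagents that add atoms: none
Why: Steglich esterification acylates the carbinol oxygen without touching the C6–O bond (retention), and low temperature with little DMAP limits attack on the allylic bromide.

Step 6
Reactants: 8 (3S,4Z)-6-[(tert-butyldiphenylsilyl)oxy]-5-iodohexa-1,4-dien-3-yl 2-(bromomethyl)acrylate
Product: 9 (5S)-3-(bromomethyl)-5-[(Z)-3-[(tert-butyldiphenylsilyl)oxy]-2-iodoprop-1-enyl]furan-2(5H)-one
Conditions: Hoveyda–Grubbs II (5 mol %), toluene, 80 °C, argon sparge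
Reagents that add atoms: none
Why: Ring-closing metathesis between the monosubstituted vinyl group and the acrylate alkene closes the five-membered butenolide (C7=C11 with CH2Br on C11), the trisubstituted iodoalkene being inert.

Step 7
Reactants: 10 S-tert-butyl thioacetate
Product: 11 1-(tert-butylsulfanyl)-1-(trimethylsilyloxy)ethene
Conditions: LDA, TMSCl (in situ quench), THF, −78 °C
Reagents that add atoms: chlorotrimethylsilane, C[Si](C)(C)Cl
Why: Kinetic enolisation and O-silylation of the thioester gives the silyl ketene thioacetal that serves as acetate enolate equivalent.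

Step 8
Reactants: 11 1-(tert-butylsulfanyl)-1-(trimethylsilyloxy)ethene; 12 tert-butyl pyruvate
Product: 14 tert-butyl (2R)-4-(tert-butylsulfanyl)-2-hydroxy-2-methyl-4-oxobutanoate, via its O-trimethylsilyl ether 13 (not isolated)
Conditions: [Cu((R,R)-t-Bu-box)](OTf)2 (10 mol %), THF, −78 °C; then 1 M HCl
Reagents that add atoms: none
Why: In this Cu(II)-bis(oxazoline)-catalysed enantioselective Mukaiyama aldol addition to the chelated pyruvate, the (R,R)-ligand, antipode of the one leading to the (S)-citramalate series, should give the (R)-tertiary carbinol (C10).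

Step 9
Reactants: 14 tert-butyl (2R)-4-(tert-butylsulfanyl)-2-hydroxy-2-methyl-4-oxobutanoate
Product: 15 tert-butyl (2R)-2-hydroxy-2-methyl-4-oxobutanoate
Conditions: DIBAL-H (2.2 equiv), CH2Cl2, −78 °C; Rochelle salt
Reagents that add atoms: none
Why: DIBAL-H reduces the thioester to the aldehyde through a stable hemithioacetal aluminate, faster than it attacks the hindered tert-butyl ester.

Step 10
Reactants: 9 (5S)-3-(bromomethyl)-5-[(Z)-3-[(tert-butyldiphenylsilyl)oxy]-2-iodoprop-1-enyl]furan-2(5H)-one; 15 tert-butyl (2R)-2-hydroxy-2-methyl-4-oxobutanoate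
Product: 16 (6S,7R,8S,10R)-diol: tert-butyl (2R,4S)-4-{(2S,3R)-2-[(Z)-3-[(tert-butyldiphenylsilyl)oxy]-2-iodoprop-1-enyl]-4-methylidene-5-oxooxolan-3-yl}-2,4-dihydroxy-2-methylbutanoate
Conditions: Zn dust, THF/sat. aq NH4Cl, 0 °C to rt
Reagents that add atoms: none
Why: In this Barbier allylation the allylzinc from 9 reacts at its γ-carbon C7 (SE2′) through a chair transition state, anti to the C6 side chain (6,7-trans) and, because the ring locks an E-type allyl geometry, with anti C7/C8 topicity, so C7 (R) and C8 (S) are relayed from C6 and the exocyclic methylene appears; the alkenyl iodide is inert to zinc.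

Step 11
Reactants: 16 (6S,7R,8S,10R)-diol; 17 (R)-2-methylbutanoic acid
Product: 18 (6S,7R,8R,10R)-8-O-[(2R)-2-methylbutanoyl] ester of the C8-inverted diol, with the C10 OH free
Conditions: PPh3, DIAD, toluene, 0 °C to rt
Reagents that add atoms: none
Why: Mitsunobu esterification installs the ester with SN2 inversion at the secondary C8 carbinol (S to R), while the tertiary C10 OH is inert and the acid stereocentre is not touched.

Step 12
Reactants: 18 (6S,7R,8R,10R)-hydroxy ester
Product: 19 (6S,7R,8R,10R)-C10 methanesulfonate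
Conditions: MsCl, Et3N, CH2Cl2, −10 to 0 °C
Reagents that add atoms: methanesulfonyl chloride, CS(=O)(=O)Cl
Why: Sulfene-type mesylation works on tertiary alcohols and forms only an O–S bond, so C10 stays (R), and the adjacent ester carbonyl disfavours ionisation, which should make the mesylate isolable.

Step 13
Reactants: 19 (6S,7R,8R,10R)-C10 methanesulfonate
Product: 21 (6R,7R,8R,10R)-(Z)-methyl enone (acetyl on C4), via 2-ethoxydiene 20 (not isolated)
Conditions: tributyl(1-ethoxyvinyl)stannane, Pd2(dba)3, AsPh3, CuI, DMF, rt to 40 °C; then 1 M HCl, THF, 0 °C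
Reagents that add atoms: tributyl(1-ethoxyvinyl)stannane, CCCC[Sn](CCCC)(CCCC)C(=C)OCC; water, O
Why: Stille coupling of the Z-alkenyl iodide with an acetyl anion equivalent goes with retention of alkene geometry, and mild hydrolysis of the enol ether releases the methyl ketone (C2–C3).

Step 14
Reactants: 21 (6R,7R,8R,10R)-(Z)-methyl enone
Product: 22 (6R,7R,8R,10R)-α-mesyloxy carboxylic acid (C1 = CO2H)
Conditions: TFA/CH2Cl2 (1:4), 0 °C
Reagents that add atoms: none
Why: Acidolysis (E1) of the tert-butyl ester should leave the secondary ester, the lactone, the α-carbonyl mesylate and the TBDPS ether untouched.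

Step 15
Reactants: 22 (6R,7R,8R,10R)-α-mesyloxy carboxylic acid
Product: 25 15-O-TBDPS ether of the target (6R,7R,8R,10S), via acyl chloride 23 (not isolated), via ten-membered β-diketone 24 (not isolated)
Conditions: 1-chloro-N,N,2-trimethylprop-1-en-1-amine, CH2Cl2, 0 °C; then syringe-pump addition to MgBr2·OEt2, i-Pr2NEt, CH2Cl2, rt to 35 °C (final ca. 1 mM)
Reagents that add atoms: none
Why: The acid is chlorinated under neutral conditions to 23, Mg(II)/amine soft enolisation deprotonates the C3 methyl ketone at C2 (the acyl chloride has no α-H), the magnesium enolate is C-acylated by C1 to give β-diketone 24 (C1–C2 bond), and the C3 enolate oxygen of 24 then displaces the C10 mesylate (O–C10 bond), the vinylogous ester 25 being the irreversible sink. The closest known reaction type is the soft-enolisation crossed Claisen synthesis of 1,3-diketones from ketones and acyl chlorides or active esters, followed by the classical closure of α′-halo or α′-sulfonyloxy 1,3-diketones to 3(2H)-furanones, that is the [3+2] union of a ketone enolate with an α-haloacyl halide, here run intramolecularly. The ten-membered carbocycle closes in a 10-exo-trig acyl substitution whose ends are pre-organised by the Z C4=C5 alkene, the trans-lactone and magnesium chelation, and the furanone closes 5-exo-tet through the in-plane lone pair of the enolate oxygen, the mode allowed for O- but not C-alkylation of such enolates. The only new stereocentre, C10, is set by backside attack on the (R)-mesylate (inversion to S), because the adjacent C1 carbonyl disfavours ionisation and SN2 substitution with inversion at tertiary α-carbonyl carbinol derivatives is established. The step needs C- over O-acylation (secured by the magnesium chelate), attack on C1 rather than on the lactone, the ester or the methylene lactone (secured by the far higher reactivity of the acyl chloride and a non-nucleophilic base), and ring closure over oligomerisation (secured by slow addition at high dilution).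

Step 16
Reactants: 25 15-O-TBDPS ether of the target
Product: 26 target, CNP0307052.2 (6R,7R,8R,10S,2′R; 4Z)
Conditions: HF·pyridine, THF, 0 °C to rt
Reagents that add atoms: none
Why: Fluoride-mediated Si–O cleavage under mildly acidic conditions should spare the Michael acceptors, the esters and the furanone.

Compound list
1 | but-2-yne-1,4-diol | OCC#CCO | starting material
2 | 4-[(tert-butyldiphenylsilyl)oxy]but-2-yn-1-ol | OCC#CCO[Si](c1ccccc1)(c1ccccc1)C(C)(C)C | intermediate
3 | cyclic sodium vinylalanate from 2 (not isolated) | [Na+].COCCO[Al-]1(OCCOC)OCC=C1CO[Si](c2ccccc2)(c2ccccc2)C(C)(C)C | intermediate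
4 | (Z)-4-[(tert-butyldiphenylsilyl)oxy]-3-iodobut-2-en-1-ol | OC/C=C(/CO[Si](c1ccccc1)(c1ccccc1)C(C)(C)C)I | intermediate
5 | (Z)-4-[(tert-butyldiphenylsilyl)oxy]-3-iodobut-2-enal | O=C/C=C(/CO[Si](c1ccccc1)(c1ccccc1)C(C)(C)C)I | intermediate
6 | (3S,4Z)-6-[(tert-butyldiphenylsilyl)oxy]-5-iodohexa-1,4-dien-3-ol | C=C[C@@H](/C=C(/CO[Si](c1ccccc1)(c1ccccc1)C(C)(C)C)I)O | intermediate
7 | 2-(bromomethyl)acrylic acid | C=C(CBr)C(=O)O | starting material
8 | (3S,4Z)-6-[(tert-butyldiphenylsilyl)oxy]-5-iodohexa-1,4-dien-3-yl 2-(bromomethyl)acrylate | C=C[C@@H](/C=C(/CO[Si](c1ccccc1)(c1ccccc1)C(C)(C)C)I)OC(=O)C(=C)CBr | intermediate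
9 | (5S)-3-(bromomethyl)-5-[(Z)-3-[(tert-butyldiphenylsilyl)oxy]-2-iodoprop-1-enyl]furan-2(5H)-one | BrCC1=C[C@@H](/C=C(/CO[Si](c2ccccc2)(c2ccccc2)C(C)(C)C)I)OC1=O | intermediate
10 | S-tert-butyl thioacetate | CC(=O)SC(C)(C)C | starting material
11 | 1-(tert-butylsulfanyl)-1-(trimethylsilyloxy)ethene | C=C(O[Si](C)(C)C)SC(C)(C)C | intermediate
12 | tert-butyl pyruvate | CC(=O)C(=O)OC(C)(C)C | starting material
13 | tert-butyl (2R)-4-(tert-butylsulfanyl)-2-methyl-4-oxo-2-(trimethylsilyloxy)butanoate (not isolated) | CC(C)(C)SC(=O)C[C@@](C(=O)OC(C)(C)C)(C)O[Si](C)(C)C | intermediate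
14 | tert-butyl (2R)-4-(tert-butylsulfanyl)-2-hydroxy-2-methyl-4-oxobutanoate | CC(C)(C)SC(=O)C[C@@](C(=O)OC(C)(C)C)(C)O | intermediate
15 | tert-butyl (2R)-2-hydroxy-2-methyl-4-oxobutanoate | O=CC[C@@](C(=O)OC(C)(C)C)(C)O | intermediate
16 | (6S,7R,8S,10R)-Barbier diol (trans-α-methylene lactone, Z-iodoalkene on C6, 8-OH, 10-OH, tert-butyl ester at C1) | C=C1C(=O)O[C@H](/C=C(/CO[Si](c2ccccc2)(c2ccccc2)C(C)(C)C)I)[C@H]1[C@H](C[C@@](C(=O)OC(C)(C)C)(C)O)O | intermediate
17 | (R)-2-methylbutanoic acid | CC[C@@H](C)C(=O)O | starting material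
18 | (6S,7R,8R,10R)-8-(2R)-2-methylbutanoate, 10-OH | C=C1C(=O)O[C@H](/C=C(/CO[Si](c2ccccc2)(c2ccccc2)C(C)(C)C)I)[C@H]1[C@@H](C[C@@](C(=O)OC(C)(C)C)(C)O)OC(=O)[C@H](C)CC | intermediate
19 | (6S,7R,8R,10R)-10-methanesulfonate | C=C1C(=O)O[C@H](/C=C(/CO[Si](c2ccccc2)(c2ccccc2)C(C)(C)C)I)[C@H]1[C@@H](C[C@@](C(=O)OC(C)(C)C)(C)OS(C)(=O)=O)OC(=O)[C@H](C)CC | intermediate
20 | (6R,7R,8R,10R)-2-ethoxydiene (not isolated) | C=C1C(=O)O[C@H](/C=C(/CO[Si](c2ccccc2)(c2ccccc2)C(C)(C)C)C(=C)OCC)[C@H]1[C@@H](C[C@@](C(=O)OC(C)(C)C)(C)OS(C)(=O)=O)OC(=O)[C@H](C)CC | intermediate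
21 | (6R,7R,8R,10R)-(Z)-methyl enone, tert-butyl ester | C=C1C(=O)O[C@H](/C=C(/CO[Si](c2ccccc2)(c2ccccc2)C(C)(C)C)C(C)=O)[C@H]1[C@@H](C[C@@](C(=O)OC(C)(C)C)(C)OS(C)(=O)=O)OC(=O)[C@H](C)CC | intermediate
22 | (6R,7R,8R,10R)-(Z)-methyl enone, α-mesyloxy acid | C=C1C(=O)O[C@H](/C=C(/CO[Si](c2ccccc2)(c2ccccc2)C(C)(C)C)C(C)=O)[C@H]1[C@@H](C[C@@](C(=O)O)(C)OS(C)(=O)=O)OC(=O)[C@H](C)CC | intermediate
23 | (6R,7R,8R,10R)-α-mesyloxyacyl chloride (not isolated) | C=C1C(=O)O[C@H](/C=C(/CO[Si](c2ccccc2)(c2ccccc2)C(C)(C)C)C(C)=O)[C@H]1[C@@H](C[C@@](C(=O)Cl)(C)OS(C)(=O)=O)OC(=O)[C@H](C)CC | intermediate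
24 | (6R,7R,8R,10R)-ten-membered 1,3-diketone with 10-OMs (not isolated) | C=C1C(=O)O[C@@H]2/C=C(/CO[Si](c3ccccc3)(c3ccccc3)C(C)(C)C)C(=O)CC(=O)[C@](C)(OS(C)(=O)=O)C[C@@H](OC(=O)[C@H](C)CC)[C@@H]12 | intermediate
25 | 15-O-TBDPS ether of the target (6R,7R,8R,10S) | C=C1C(=O)O[C@@H]2/C=C(/CO[Si](c4ccccc4)(c4ccccc4)C(C)(C)C)C3=CC(=O)[C@](C)(C[C@@H](OC(=O)[C@H](C)CC)[C@@H]12)O3 | intermediate
26 | CNP0307052.2 | C=C1C(=O)O[C@@H]2/C=C(/CO)C3=CC(=O)[C@](C)(C[C@@H](OC(=O)[C@H](C)CC)[C@@H]12)O3 | target

Total step count: 16. Longest linear sequence: 13 (steps 1–6 and 10–16).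

Steps most likely to fail

1. Step 15. Closure at the hindered acyl carbon may be slow. Intermolecular acylation, hydrolysis of the acyl chloride or Z-to-E isomerisation of the enone could then overtake it. Bromide exchange or ionisation at C10 before ring closure would erode the inversion. The fallback moves the macrocyclisation to the aldehyde oxidation level and separates the two bond formations. It sets out from 23 and comes back at 24, then 25. Compound 23 would be reduced with LiAlH(O-t-Bu)3 at −78 °C to the α-mesyloxy aldehyde F1. A boron-mediated intramolecular aldol addition (c-Hex2BCl, Et3N, high dilution) of the methyl ketone to this more reactive electrophile would close the ring as the ten-membered β-hydroxy ketone F2. Dess–Martin oxidation would give 24, now isolated. A halide-free base (Cs2CO3, MeCN) would then close the furanone to 25.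

2. Step 11. SN2 attack at the hindered C8 carbinol may be slow. Elimination towards C7, or participation of the tert-butyl ester carbonyl (lactonisation with loss of isobutene), could then compete. The fallback sets the C8 configuration in the C–C bond formation instead of by inversion. It sets out from 6 and comes back at 18. Compound 6 would be esterified with 2-[(trimethylsilyl)methyl]acrylic acid to the silylmethyl acrylate F3. Ring-closing metathesis would give the allylsilane butenolide F4. A BF3·OEt2-promoted Hosomi–Sakurai addition to 15 through an open, syn-selective transition state, anti to the C6 side chain, would give the (8R)-diol F5. A Steglich esterification with 17 (retention) would then give 18.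

3. Step 6. The allylic bromide may degrade the ruthenium catalyst, and the electron-poor 1,1-disubstituted alkene may engage slowly, so homodimerisation at the vinyl group could win. The fallback closes the ring first and installs CH2Br afterwards. It sets out from 6 and comes back at 9. Compound 6 would be acylated with acryloyl chloride to the acrylate F6. Ring-closing metathesis of this simpler diene would give the α-unsubstituted butenolide F7. A Morita–Baylis–Hillman hydroxymethylation with formaldehyde would give the 3-(hydroxymethyl)butenolide F8. An Appel bromination (CBr4, PPh3) would then give 9.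

Further compounds
F1 | step 15 | (6R,7R,8R,10R)-α-mesyloxy aldehyde | C=C1C(=O)O[C@H](/C=C(/CO[Si](c2ccccc2)(c2ccccc2)C(C)(C)C)C(C)=O)[C@H]1[C@@H](C[C@@](C=O)(C)OS(C)(=O)=O)OC(=O)[C@H](C)CC
F2 | step 15 | ten-membered β-hydroxy ketone (C1 carbinol configuration open, erased on oxidation) | C=C1C(=O)O[C@@H]2/C=C(/CO[Si](c3ccccc3)(c3ccccc3)C(C)(C)C)C(=O)CC(O)[C@](C)(OS(C)(=O)=O)C[C@@H](OC(=O)[C@H](C)CC)[C@@H]12
F3 | step 11 | (3S,4Z)-6-[(tert-butyldiphenylsilyl)oxy]-5-iodohexa-1,4-dien-3-yl 2-[(trimethylsilyl)methyl]acrylate | C=C[C@@H](/C=C(/CO[Si](c1ccccc1)(c1ccccc1)C(C)(C)C)I)OC(=O)C(=C)C[Si](C)(C)C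
F4 | step 11 | (5S)-5-[(Z)-3-[(tert-butyldiphenylsilyl)oxy]-2-iodoprop-1-enyl]-3-[(trimethylsilyl)methyl]furan-2(5H)-one | C[Si](C)(C)CC1=C[C@@H](/C=C(/CO[Si](c2ccccc2)(c2ccccc2)C(C)(C)C)I)OC1=O
F5 | step 11 | (6S,7R,8R,10R)-diol (C8 epimer of 16) | C=C1C(=O)O[C@H](/C=C(/CO[Si](c2ccccc2)(c2ccccc2)C(C)(C)C)I)[C@H]1[C@@H](C[C@@](C(=O)OC(C)(C)C)(C)O)O
F6 | step 6 | (3S,4Z)-6-[(tert-butyldiphenylsilyl)oxy]-5-iodohexa-1,4-dien-3-yl acrylate | C=C[C@@H](/C=C(/CO[Si](c1ccccc1)(c1ccccc1)C(C)(C)C)I)OC(=O)C=C
F7 | step 6 | (5S)-5-[(Z)-3-[(tert-butyldiphenylsilyl)oxy]-2-iodoprop-1-enyl]furan-2(5H)-one | O=C1C=C[C@@H](/C=C(/CO[Si](c2ccccc2)(c2ccccc2)C(C)(C)C)I)O1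
F8 | step 6 | (5S)-5-[(Z)-3-[(tert-butyldiphenylsilyl)oxy]-2-iodoprop-1-enyl]-3-(hydroxymethyl)furan-2(5H)-one | OCC1=C[C@@H](/C=C(/CO[Si](c2ccccc2)(c2ccccc2)C(C)(C)C)I)OC1=O
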